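A leftover is where you start: in the winter run, which is the very flask you are asked about, 41.3% of the starting material still stands at 3.00 d, while the target climbs slowly.

in all of them: starting material 0.68 M; reagent 0.816 M; protic impurity 0.0136 M; free catalyst 33 mM

|  | second substrate | remark | time |
|---|---|---|---|
| winter | 0.68 M | the very flask that is asked about, followed so far |  |
| flask | 0.680 M |  | 6.0 d |

winter run (percent of the starting material charged)

| time / d | target / % | starting material / % |
|---|---|---|
| 0.250 | 12.3 | 85.2 |
| 0.417 | 19.3 | 74.8 |
| 0.833 | 31.1 | 66.7 |
| 1.67 | 46.5 | 47.2 |
| 3.00 | 54.9 | 41.3 |

(standard deviation of a reading: 1 percentage point)

- target present at 6.0 d, in percent of the starting material charged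
- starting material present at 6.0 d, in percent of the starting material charged



The reagent is less than the two substrates together, so take the symmetric case as the zero of your scale and suppose that the two equally charged substrates draw on the reagent evenly. That split serves 60.0% of each charge; call c(reagent) divided by c(starting material) plus c(second substrate) the even share, with the reagent as limiting reagent.

Now draw the target. Your first reading gives a starting slope of about 0.492 /d, and that line meets the level of the even share at 1.22 d, the knee. Between the last two readings the slope is down to 0.0632 /d. The 5.1 percentage points still open at 3.00 d close at that slope in 0.807 d, so I expect the curve to be flat by 6.0 d. The protic impurity, taken one to one, claims 2.00% of the starting material. My reckoning is therefore 60.0% target and 38.0% starting material.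

The forecast differs: “The sag suggests the catalyst is slowly dying, or possibly reversibility”. It gives 63% target (56% to 71%) and 33% starting material (25% to 39%).

This flask gives 56.0% target and 40.0% starting material.

    starting material + protic impurity → quenched substrate (k = 0.0105 /M/min)
    reagent + catalyst intermediate A → free catalyst + target (k = 0.0251 /M/min)
    second substrate + free catalyst ⇌ catalyst intermediate B (K = 2.20 /M, k = 0.0259 /M/min)
    reagent + catalyst intermediate B → free catalyst + second product (k = 0.0837 /M/min)
    starting material + free catalyst ⇌ catalyst intermediate A (K = 3.72 /M, k = 0.0357 /M/min)

At 6.00 d this flask holds 0.089% of its reagent charge, less than the 40% of its starting material charge, and its 0.434 M of second product stands beside 0.381 M of target, whose 56.0% is 4 points less than the even share of 60.0%. A neighbour flask charged with 0.20 M of reagent has an even share of 14.7%, and it ends with 11.7% target and 84.0% starting material.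

(The readings are calculated from invented constants; scatter was added.)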